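**The chain.** G.Z is the product I want. X gives G, and E gives Z while exchanging with L. G and Z join to G.Z, which exchanges with D, and two G can pair off to G2 instead.

| flask | X | E | time | remark |
|---|---|---|---|---|
| dawn | 0.061 M | 0.0549 M (fed, over 4.0 h) | 10 h | all else is in the flask from the start; the feed brings no volume worth counting |
| dusk | 0.061 M (fed, over 4.0 h) | 0.0549 M | 10 h | all else is in the flask from the start; the feed brings no volume worth counting |
| spring | 0.061 M | 0.0549 M | 10 h | everything together at the start |

- the best flask by amount of G.Z, in percent of the X charged; "all alike" if 1.5 percentage points covers them all (dawn / dusk / spring / all alike)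
- amount of G.Z at the end, in percent of the X charged, dawn
- amount of G.Z at the end, in percent of the X charged, dusk
- amount of G.Z at the end, in percent of the X charged, spring

- a species is counted by the X in it: one G2 counts as two
- where a step has two of a species, its rate is k times that concentration squared, and two are used at each turn
- run time (dawn): 10 h

    X → G (k1 = 3.00 × 10⁻⁴ s⁻¹)
    E → Z (k2 = 1.45 × 10⁻⁴ s⁻¹)
    G + Z → G.Z (k3 = 0.166 L mol⁻¹ s⁻¹)
    2 G → G2 (k4 = 0.0147 L mol⁻¹ s⁻¹)
    E ⇌ L (K5 = 0.826, k5 = 0.00130 s⁻¹)
    G.Z ⇌ D (K6 = 0.667, k6 = 8.28 × 10⁻⁴ s⁻¹)

**End share.** I ask first what the end must look like. G.Z and D relax with a half-life of 0.0930 h, much shorter than the 10 h of the run, so the coupled material ends split by 0.667 parts of D to one of G.Z. The fraction standing as G.Z is 0.600, and I call it the G.Z share.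

**Z supply.** E and L relax within 0.0670 h, much faster than the 1.3 h half-life of E towards Z. So the E-and-L pool loses Z at a diluted constant of 0.286 h⁻¹.

**Race window.** In spring, G starts arriving at 0.0659 M h⁻¹ and Z at 0.0157 M h⁻¹, which is slower. The supply of Z is therefore the rate-limiting step of coupling, and the surplus G pairs off. Coupled product is then the Z made while G lasts. As a first guess, G lasts 5 half-lives of X, which is 3.21 h after X is in, so dusk adds its feed time. Multiplying by the share, I get 32.4 % for spring and 47.1 % for dusk. For dawn, where the pool itself grows from the feed, I get 15.0 %. Dusk comes out best.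

**Weak link.** The cut-off is the guess. In spring, the two supplies cross at 1.81 h, and after that the stock of G must make up the difference. From the crossing to the cut-off, the pool gives 0.0108 M of Z while X still gives 0.00676 M of G, so the stock must cover 0.00406 M. Pairing goes on spending that stock, and I cannot tell by hand whether it lasts, so the window stays an estimate, and I commit to it as one.

**The result.** The forecast names dusk, with 16.7 % for dawn, 48.2 % for dusk and 33.6 % for spring, each above mine: “The outcome is a race between G+Z coupling and G dimerisation.” The simulation gives dusk, with 16.8 % for dawn, 47.1 % for dusk and 32.9 % for spring.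

**Share again.** Dusk at 10.0 h holds 47.1 % as G.Z and 31.4 % as D, and the share on their sum gives 47.1 %. A neighbour of dawn is fed 0.22 M of E, which is 3.61 equiv to X, and ends with 0 % of its X left and 47.9 % as G2. The coupled part there is 52.1 %, so the share predicts 31.3 % as G.Z. That neighbour of dawn stands at 31.3 % of G.Z, with 20.9 % as D.

Its constants are those of an exercise; the flask was simulated.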